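The dusk run makes more other capture product than target, 33.8% against 4.6% at 80.0 s, and I want to know how far that split carries to a new flask.

| flask | solid substrate | first nucleophile | gas | remark | time |
|---|---|---|---|---|---|
| dusk | 2 M | 0.50 M | 200 mM (held) | run made earlier |  |
| flask | 1.0 M | 0.500 M | 200 mM (held) |  | 4.0 min |

dusk run (percent of the solid substrate charged)

| time / s | target / % | other capture product / % | solid substrate / % |
|---|---|---|---|
| 12.0 | 0.7 | 2.8 | 92.7 |
| 25.0 | 0.7 | 7.9 | 85.7 |
| 40.0 | 2.3 | 15.6 | 77.8 |
| 50.0 | 2.4 | 19.7 | 73.0 |
| 60.0 | 3.2 | 24.1 | 67.5 |
| 80.0 | 4.6 | 33.8 | 56.9 |

(each reading ± 0.3 percentage points)

- ratio of target to other capture product at 5.0 s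
- ratio of target to other capture product at 4.0 min
- which of target and other capture product there is more of at 4.0 min

- given per volume of solution although it is solid: solid substrate
- at the start none of second nucleophile is dissolved
- what was read earlier has a scatter of 0.3 percentage points, one standard deviation
- steps thought possible: solid substrate <-> starting material; gas <-> second nucleophile; second nucleophile + intermediate -> other capture product; first nucleophile <-> dormant form; first nucleophile + intermediate -> target; starting material <-> intermediate
- at the start none of the solid substrate is in solution

Among the steps thought possible, the two nucleophiles compete for the intermediate, so the products should form in the ratio of the two nucleophile levels, each weighted by its rate constant. My bench rule follows from this: with the gas held, I take the latest ratio of target to other capture product and divide it by the first nucleophile charge. I call this the capture ratio per molar, a selectivity factor at the working level of second nucleophile, and the last reading of the dusk run gives 0.272 M⁻¹. The new flask has the dusk run's gas and first nucleophile charge, and the dusk products at that reading already equal 76.8% of the new flask's solid charge. For 4.0 min I therefore commit to 0.136, with other capture product ahead.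

The rule needs a working level of second nucleophile, and none is dissolved at the start. At 12.0 s in the dusk run the ratio reads 0.250, which is 1.84 times the latest one of that run, though its target reading of 0.7% carries a scatter of 0.3 percentage points. The asked 5.0 s comes earlier than that first reading, at 0.417 of its time, so it lies beyond the border of the rule, and there I expect a ratio above that reading but commit to no number.

The forecast gives 0.3 at 5.0 s, 0.13 at 4.0 min, and other capture product ahead, reasoning that “the second nucleophile starts at zero and builds up over several seconds”. Its late figure is slightly below mine, and it puts a number on the early time, where I give none.

The flask gives 0.379 at 5.0 s and 0.114 at 4.0 min, with other capture product ahead.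

    solid substrate ⇌ starting material, rate k1*(cs1 - [starting material]) while solid is left; crystals form when [starting material] > cs1 (solubility = 0.510 M, k = 0.0260 s⁻¹)
    gas ⇌ second nucleophile, rate k2*(csat - [second nucleophile]) (kL = 0.130 s⁻¹)
    second nucleophile + intermediate → other capture product (k = 330 M⁻¹ s⁻¹)
    first nucleophile ⇌ dormant form (K = 0.530, k = 0.0290 s⁻¹)
    first nucleophile + intermediate → target (k = 16.0 M⁻¹ s⁻¹)
    starting material ⇌ intermediate (K = 0.0700, k = 0.100 s⁻¹)

At 4.00 min the flask holds first nucleophile at 52.0% of its charge, beside 0.138 M of dormant form. My 0.136 for this flask is 1.19 times its result. For the neighbour charged with 0.30 M of first nucleophile, the capture ratio per molar gives 0.0816. That neighbour gives 0.0693, which is 0.608 of this flask's ratio, against a charge ratio of 0.600.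

Readings and results come from a simulation on assumed constants; scatter was added.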